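Alder must end with a leftover: 16.0 mM of nucleophile against 20 mM of solid electrophile makes nucleophile the limiting reagent and caps the reacted part at 80.0 %.

the same everywhere: solid electrophile 20 mM
- midnight: nucleophile 20 mM; run made earlier
- dusk: nucleophile 30 mM; run made earlier
- alder: nucleophile 16.0 mM; time 1.5 h
- maple: nucleophile 21.0 mM; time 1.5 h

| run | time / min | solid electrophile / % | product / % |
|---|---|---|---|
| midnight | 8.00 | 35.3 | 30.4 |
| midnight | 25.0 | 0 | 58.5 |
| midnight | 40.0 | 0 | 68.0 |
| midnight | 60.0 | 0.5 | 76.7 |
| midnight | 90.0 | 0 | 84.2 |
| dusk | 8.00 | 32.6 | 39.8 |
| dusk | 15.0 | 0.2 | 66.1 |
| dusk | 25.0 | 0 | 78.3 |
| dusk | 50.0 | 0 | 90.6 |
| dusk | 90.0 | 0.5 | 98.3 |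

(readings scatter by 0.5 percentage points)

- acid set free is meant together with its crystals
- solid, in amounts per volume of the solution: crystals, solid electrophile
- the analysis behind the earlier runs scatters by 0.5 percentage points, standard deviation
- reactions considered so far: electrophile + nucleophile -> acid set free + product; nucleophile + acid set free <-> protonated nucleophile; crystals <-> acid set free; solid electrophile <-> electrophile
- at the start none of the solid electrophile is in solution
- what has only dissolved of solid electrophile counts as not reacted

- part of the solid electrophile that has reacted (what has only dissolved counts as not reacted) at the end, alder
- part of the solid electrophile that has reacted (what has only dissolved counts as not reacted) at the end, maple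
- what raising the concentration of nucleophile from its lowest to its highest value here does to the part of the solid electrophile that has reacted (what has only dissolved counts as not reacted) (changes below 5 percentage points count as none) (it falls / it rises / no change)

Does the acid lower that cap? If each acid set free held one nucleophile as protonated nucleophile, midnight would stall at half of its charge, but its product reads 84.2 % at 90.0 min, more than that half, so we take it that the acid goes into crystals and the cap stands.

How fast is the approach? If the rate is second order, then with equal charges 1/[electrophile] climbs in a straight line, and we read [electrophile] as the charge less the product from 25.0 min on, where midnight's solid electrophile reads 0 %; midnight's product readings at 25.0 min and 90.0 min give a slope of 0.00301 /mM/min. This is our effective second-order constant, with nucleophile counted free and protonated together. That line meets the charged value at 1.62 min, where we start the clock. Dusk, from 25.0 min to 90.0 min, reads 0.00341 /mM/min, more than midnight's; we keep midnight's.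

Does alder reach its cap? Under the same second-order rate with unequal charges, the logarithm of the larger concentration over the smaller rises from its charged value by the constant times the excess times the clock time. For alder that rise is 1.07, so the logarithm reaches 1.29, leaving by our reckoning 1.52 mM of nucleophile, free and protonated together, and a reacted part of 72.4 %, short of the cap. Maple, with electrophile as limiting reagent, has a rise of 0.266, smaller than alder's, and leaves 2.70 mM of electrophile, a reacted part of 86.5 %. The part reacted thus rises by 14 percentage points, beyond the margin.

The forecast gives 72 % for alder and 86.5 % for maple, and of the trend, it rises, holding that “the acid must leave as crystals”.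

The flasks give 73.1 % for alder and 86.8 % for maple, and the answer on the trend is: it rises, by 14 points.

    electrophile + nucleophile → acid set free + product (k = 13.0 /M/min)
    nucleophile + acid set free ⇌ protonated nucleophile, settled at all times (K = 2300 /M)
    crystals ⇌ acid set free, rate k3*(cs3 - [acid set free]) while solid is left; crystals form when [acid set free] > cs3 (solubility = 0.330 mM, k = 0.150 /min)
    solid electrophile ⇌ electrophile, rate k4*(cs4 - [electrophile]) while solid is left; crystals form when [electrophile] > cs4 (solubility = 19.0 mM, k = 0.110 /min)

At 1.50 h alder holds electrophile 26.9 %, nucleophile 3.03 % of its own charge and protonated nucleophile 0.898 mM, so the logarithm of electrophile over nucleophile, free and protonated together, stands at 1.36 against our 1.29. For a neighbour of maple charged with 5.2 mM of nucleophile, the same constant gives a rise of 3.94, leaving by our reckoning 0.0749 mM of nucleophile, free and protonated together, and a reacted part of 25.6 %. That flask gives 26.0 %.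

The readings stem from a simulated flask with made-up constants, and the scatter is random.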